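**Plan**
Retrosynthesis: cut the angelate at O9, the exocyclic C11=C13 (formaldehyde), the lactone at C8–O and C11–C12 (CO2 as the one-carbon piece), C7–C11 (Claisen), the C10 vinyl and methyl groups and C5–C4, back to 4,4-dimethoxycyclohexa-2,5-dienone, whose ring becomes the cyclohexane.
Forward: the carbocycle is present from the start; substituents are set in the order C5 arm (masked acrolein), C10 methyl and vinyl, 9β-ol, C7 acetamide (alkene moves to C8=C9), 6β-ol, 8α,9α-epoxide, 8β-bromo-9α-ol; the lactone ring closes in step 15, followed by methylenation, angelate and deprotection.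
Enabling feature: O8 and O9 are cis (both α) on adjacent ring carbons while the C7 side chain is β, so the γ-lactone is trans-fused to the cyclohexane. A C11 carboxylate cannot reach the rear of C8, but the 9α-oxygen can carry CO2 to C8 through a cis-fused five-membered carbonate, and an alkoxide can then hand the carbonyl carbon to the C11 enolate.
Stereochemistry: C5 from Rh/(R)-BINAP conjugate addition; C10 from alkylation and aldol anti to the C5 arm; C7 by suprafacial [3,3] transfer from the 9β-ol; C6 by LiBH(s-Bu)3; C9 and C8 by α-face epoxidation, diaxial bromide opening and inversion at C8 by the carbonate oxygen.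

Key step: step 15

Remark: ring carbons keep the target's elemane numbers (C10 quaternary, C9 angelate carbinol, C8 lactone O-carbon, C7 lactone C-carbon, C6 free carbinol, C5 acrolein-bearing carbon); β is the face of the C10 methyl group, α that of the C10 vinyl group.

Step 1
Reactants: 1 3,3-diethoxyprop-1-yne
Product: 2 2-ethynyl-5,5-dimethyl-1,3-dioxane
Conditions: 2,2-dimethylpropane-1,3-diol, TsOH (cat.), cyclohexane, 80 °C, removal of EtOH
Reagents that add atoms: 2,2-dimethylpropane-1,3-diol, OCC(C)(C)CO
Why: Acid-catalysed transacetalisation driven by distilling off ethanol should give the more robust cyclic acetal; no stereocentre is involved.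

Step 2
Reactants: 2 2-ethynyl-5,5-dimethyl-1,3-dioxane
Product: 4 2-[1-(5,5-dimethyl-1,3-dioxan-2-yl)ethenyl]-4,4,5,5-tetramethyl-1,3,2-dioxaborolane, via alkenylalane 3 (not isolated)
Conditions: NiCl2(dppp) (3 mol %), (i-Bu)2AlH, THF, 0 → 22 °C; then MeOBpin, 0 → 80 °C
Reagents that add atoms: 2-methoxy-4,4,5,5-tetramethyl-1,3,2-dioxaborolane, COB1OC(C)(C)C(C)(C)O1
Why: Nickel-catalysed Markovnikov (α-selective) hydroalumination of the terminal alkyne followed by aluminium-to-boron exchange should give the 1,1-disubstituted alkenylboronate.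

Step 3
Reactants: 5 4,4-dimethoxycyclohexa-2,5-dien-1-one; 4 alkenylboronate
Product: 6 (5R)-5-[1-(5,5-dimethyl-1,3-dioxan-2-yl)ethenyl]-4,4-dimethoxycyclohex-2-en-1-one
Conditions: Rh(acac)(C2H4)2 (3 mol %), (R)-BINAP (3.3 mol %), 4 (1.1 equiv), KOH (aq.), 1,4-dioxane, 50 °C
Reagents that add atoms: none
Why: Hayashi–Miyaura rhodium-catalysed asymmetric 1,4-addition of the alkenylboron reagent should desymmetrise the dienone, (R)-BINAP being the antipode expected by the usual facial model to set C5 as drawn (arm β).

Step 4
Reactants: 6 enone with C5 arm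
Product: 7 (5R,6S)-6-methyl derivative of 6 (methyl on C10, trans to the C5 arm)
Conditions: LiN(i-Pr)2, THF, −78 °C; MeI, DMPU, −78 → −20 °C
Reagents that add atoms: iodomethane, CI
Why: Kinetic α′-enolate alkylation of the enone should introduce the C10 methyl group anti to the neighbouring C5 arm (this centre is re-set in step 5).

Step 5
Reactants: 7 C10-methyl enone
Product: 8 enone with quaternary C10 carrying 10β-methyl and 10α-(1-hydroxyethyl) (both carbinol epimers)
Conditions: LiN(i-Pr)2, THF, −78 → −40 °C; CH3CHO, −78 °C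
Reagents that add atoms: acetaldehyde, CC=O
Why: Aldol addition of the tetrasubstituted α′-enolate should take acetaldehyde on the face anti to the C5 arm, which fixes the quaternary C10 with methyl β and the two-carbon unit α.

Step 6
Reactants: 8 aldol
Product: 10 enone with quaternary C10 carrying 10β-methyl and 10α-vinyl, via mesylate 9 (not isolated)
Conditions: MsCl, Et3N, CH2Cl2, 0 °C; then DBU, toluene, 100 °C
Reagents that add atoms: none
Why: E2 elimination of the secondary mesylate can only run toward the methyl group because C10 carries no hydrogen, so both carbinol epimers should converge on the vinyl group.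

Step 7
Reactants: 10 C10-vinyl enone
Product: 11 9β-allylic alcohol (C7=C8 alkene, C6 dimethyl ketal)
Conditions: NaBH4, CeCl3·7H2O, MeOH, −78 °C
Reagents that add atoms: none
Why: Luche 1,2-reduction should deliver hydride axially from the α face, anti to the pseudo-axial C10 methyl group, giving the 9β-ol.

Step 8
Reactants: 11 9β-allylic alcohol
Product: 13 N,N-dimethyl-2-(cyclohexenyl)acetamide with 7β-CH2CONMe2 and a C8=C9 alkene, via ketene N,O-acetal 12 (not isolated)
Conditions: MeC(OMe)2NMe2, xylenes, 140 °C
Reagents that add atoms: N,N-dimethylacetamide dimethyl acetal, COC(C)(OC)N(C)C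
Why: Eschenmoser–Claisen [3,3]-rearrangement is suprafacial, so the C9–O bond on the β face should be traded for a C7–C11 bond on the β face while the alkene moves to C8=C9.

Step 9
Reactants: 13 ketal amide
Product: 14 C6 ketone (β,γ-unsaturated, C8=C9)
Conditions: oxalic acid (10 % aq.), SiO2, CH2Cl2, 22 °C
Reagents that add atoms: water, O
Why: Mild hydrolysis should cleave the strained ketone dimethyl ketal selectively while the dioxane acetal and the unconjugated alkene survive; C7 is epimerisable here but its equatorial (β) arrangement is also the thermodynamic one.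

Step 10
Reactants: 14 C6 ketone
Product: 15 6β-alcohol
Conditions: LiBH(s-Bu)3, THF, −78 °C
Reagents that add atoms: none
Why: The bulky hydride should attack the ketone from the α face (equatorial attack, the β face being screened by the syn-axial C10 methyl group), giving the axial 6β-ol cis to both flanking substituents.

Step 11
Reactants: 15 6β-alcohol
Product: 16 6β-triethylsilyl ether
Conditions: Et3SiCl, imidazole, DMAP (cat.), DMF, 40 °C
Reagents that add atoms: chlorotriethylsilane, CC[Si](Cl)(CC)CC
Why: Standard silylation under non-Lewis-acidic conditions should protect O6 without touching the dioxane acetal, so that O9 is the only free hydroxyl after step 15.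

Step 12
Reactants: 16 silyl ether amide
Product: 17 aldehyde (7β-CH2CHO)
Conditions: LiAlH(OEt)3, Et2O, 0 °C; aq. KNaC4H4O6
Reagents that add atoms: none
Why: Partial reduction of the tertiary amide stops at the hemiaminal aluminate, which should release the aldehyde on work-up.

Step 13
Reactants: 17 alkene aldehyde
Product: 18 8α,9α-epoxide
Conditions: dimethyldioxirane (1.1 equiv), acetone, 0 °C
Reagents that add atoms: dimethyldioxirane, CC1(C)OO1
Why: Electrophilic epoxidation should take the cis ring alkene from the α face (the β face is blocked by the pseudo-axial C10 methyl and the axial 6β-silyloxy group), in preference to the hindered vinyl group, the acetal-deactivated alkene and the aldehyde; this sets C9 and provisionally C8.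

Step 14
Reactants: 18 8α,9α-epoxide
Product: 19 8β-bromo-9α-hydroxy aldehyde
Conditions: Li2NiBr4, THF, 0 → 22 °C
Reagents that add atoms: dilithium tetrabromonickelate, [Li+].[Li+].Br[Ni-2](Br)(Br)Br
Why: Trans-diaxial (Fürst–Plattner) opening by bromide should occur at C8 rather than at the neopentyl C9, giving the 8β-bromide anti-periplanar to the 9α-hydroxyl.

Step 15
Reactants: 19 8β-bromo-9α-hydroxy aldehyde
Product: 21 trans-fused 8α,12-lactone carrying an 11-formyl group (enolised) and a free 9α-hydroxyl, via cyclic carbonate 20 (not isolated)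
Conditions: DBU (2 equiv), CO2 (1 atm), DMF, 0 → 25 °C; argon purge; then t-BuOK (3 equiv, THF), 0 → 25 °C; aq. citric acid
Reagents that add atoms: carbon dioxide, O=C=O
Why: Proposed new method: DBU and CO2 should turn the 9α-hydroxyl into an alkyl carbonate anion whose oxygen displaces the trans-diaxial 8β-bromide (5-exo-tet, inversion), giving the cis-fused 8α,9α-carbonate 20 and with it the C8–O bond; t-BuOK should then open 20 reversibly to the acyclic 8-O tert-butyl carbonate and form the C11 aldehyde enolate, which attacks the carbonate carbonyl (5-exo-trig, crossed Claisen condensation) to make the C11–C12 bond and the trans-fused lactone while the 9α-alkoxide is released. The closest known reaction types are the base/CO2 conversion of halohydrins into cyclic carbonates and the C-acylation of carbonyl enolates by dialkyl carbonates. The cyclic carbonate itself cannot be attacked by C11, because C11 (β on C7) and O9 (α) are trans-1,3 and cannot share a ring, which is why the alkoxide relay is needed; the isomeric 9-O carbonate is unproductive and returns to 20. The only stereocentre formed is C8, fixed by SN2 inversion of the 8β-bromide; C11 stays enolised. The step needs carbonate substitution to win over epoxide re-closure and E2 (secured by CO2 saturation and the anti-periplanar Br/O arrangement) and C- over O-acylation (secured by the β-formyl lactone enolate as thermodynamic sink).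

Step 16
Reactants: 21 11-formyl lactone
Product: 22 α-methylene lactone with free 9α-hydroxyl
Conditions: (CH2O)n, K2CO3, THF, 50 °C
Reagents that add atoms: formaldehyde, C=O
Why: Deformylative α-methylenation (aldol with formaldehyde, C→O formyl transfer, E1cB loss of formate) of an α-formyl γ-lactone should install the exocyclic methylene.

Step 17
Reactants: 22 α-methylene lactone alcohol
Product: 23 9α-angelate
Conditions: angelic acid, 2,4,6-trichlorobenzoyl chloride, Et3N, toluene, 22 °C; then 22, 80 °C
Reagents that add atoms: (Z)-2-methylbut-2-enoic acid (angelic acid), C/C=C(/C)C(=O)O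
Why: Yamaguchi esterification through the mixed anhydride without DMAP should acylate the hindered axial 9α-hydroxyl while keeping the Z geometry of the angelate.

Step 18
Reactants: 23 protected angelate
Product: 24 target
Conditions: CF3CO2H/H2O/THF (1:1:4), 0 → 22 °C
Reagents that add atoms: water, O
Why: Aqueous acid should cleave the triethylsilyl ether and hydrolyse the dioxane acetal to the 2-substituted acrolein in one operation, leaving the lactone and the angelate untouched.

**Compound list**
1 | 3,3-diethoxyprop-1-yne | C#CC(OCC)OCC | starting material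
2 | 2-ethynyl-5,5-dimethyl-1,3-dioxane | C#CC1OCC(C)(C)CO1 | intermediate
3 | [1-(5,5-dimethyl-1,3-dioxan-2-yl)ethenyl]bis(2-methylpropyl)alane | C=C([Al](CC(C)C)CC(C)C)C1OCC(C)(C)CO1 | intermediate
4 | 2-[1-(5,5-dimethyl-1,3-dioxan-2-yl)ethenyl]-4,4,5,5-tetramethyl-1,3,2-dioxaborolane | C=C(B1OC(C)(C)C(C)(C)O1)C2OCC(C)(C)CO2 | intermediate
5 | 4,4-dimethoxycyclohexa-2,5-dien-1-one | COC1(OC)C=CC(=O)C=C1 | starting material
6 | (5R)-5-[1-(5,5-dimethyl-1,3-dioxan-2-yl)ethenyl]-4,4-dimethoxycyclohex-2-en-1-one (C5 arm β) | O=C1C=CC(OC)(OC)[C@H](C1)C(=C)C2OCC(C)(C)CO2 | intermediate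
7 | (5R,6S)-6-methyl derivative of 6 (C10 methyl trans to the C5 arm) | O=C1C=CC(OC)(OC)[C@H]([C@@H]1C)C(=C)C2OCC(C)(C)CO2 | intermediate
8 | enone with quaternary C10: 10β-methyl, 10α-(1-hydroxyethyl), both carbinol epimers | O=C1C=CC(OC)(OC)[C@H]([C@]1(C)C(C)O)C(=C)C2OCC(C)(C)CO2 | intermediate
9 | methanesulfonate of 8 | O=C1C=CC(OC)(OC)[C@H]([C@]1(C)C(C)OS(C)(=O)=O)C(=C)C2OCC(C)(C)CO2 | intermediate
10 | enone with quaternary C10: 10β-methyl, 10α-vinyl | O=C1C=CC(OC)(OC)[C@H]([C@]1(C)C=C)C(=C)C2OCC(C)(C)CO2 | intermediate
11 | 9β-allylic alcohol (C7=C8, C6 dimethyl ketal) | O[C@H]1C=CC(OC)(OC)[C@H]([C@]1(C)C=C)C(=C)C2OCC(C)(C)CO2 | intermediate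
12 | 1-(dimethylamino)ethenyl ether of 11 (ketene N,O-acetal) | C=C(N(C)C)O[C@H]1C=CC(OC)(OC)[C@H]([C@]1(C)C=C)C(=C)C2OCC(C)(C)CO2 | intermediate
13 | cyclohexene (C8=C9) with 7β-CH2CONMe2, 6,6-dimethoxy, 5β-arm, 10β-methyl, 10α-vinyl | C1=C[C@@H](CC(=O)N(C)C)C(OC)(OC)[C@H]([C@]1(C)C=C)C(=C)C2OCC(C)(C)CO2 | intermediate
14 | C6 ketone of 13 | C1=C[C@@H](CC(=O)N(C)C)C(=O)[C@H]([C@]1(C)C=C)C(=C)C2OCC(C)(C)CO2 | intermediate
15 | 6β-alcohol | C1=C[C@@H](CC(=O)N(C)C)[C@@H](O)[C@H]([C@]1(C)C=C)C(=C)C2OCC(C)(C)CO2 | intermediate
16 | 6β-triethylsilyl ether | C1=C[C@@H](CC(=O)N(C)C)[C@@H](O[Si](CC)(CC)CC)[C@H]([C@]1(C)C=C)C(=C)C2OCC(C)(C)CO2 | intermediate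
17 | aldehyde (7β-CH2CHO), 6β-OSiEt3, C8=C9 | C1=C[C@@H](CC=O)[C@@H](O[Si](CC)(CC)CC)[C@H]([C@]1(C)C=C)C(=C)C2OCC(C)(C)CO2 | intermediate
18 | 8α,9α-epoxide of 17 | C=C[C@]1(C)[C@@H]2O[C@@H]2[C@@H](CC=O)[C@@H](O[Si](CC)(CC)CC)[C@H]1C(=C)C3OCC(C)(C)CO3 | intermediate
19 | 8β-bromo-9α-hydroxy aldehyde | C=C[C@]1(C)[C@H](O)[C@@H](Br)[C@@H](CC=O)[C@@H](O[Si](CC)(CC)CC)[C@H]1C(=C)C2OCC(C)(C)CO2 | intermediate
20 | 8α,9α-cyclic carbonate (cis-fused) of the aldehyde | C=C[C@]1(C)[C@@H]2OC(=O)O[C@@H]2[C@@H](CC=O)[C@@H](O[Si](CC)(CC)CC)[C@H]1C(=C)C3OCC(C)(C)CO3 | intermediate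
21 | trans-fused 8α,12-lactone with 11-formyl (drawn as the formyl tautomer, enolised), 9α-OH, 6β-OSiEt3 | C=C[C@]1(C)[C@H](O)[C@@H]2OC(=O)C(C=O)[C@H]2[C@@H](O[Si](CC)(CC)CC)[C@H]1C(=C)C3OCC(C)(C)CO3 | intermediate
22 | α-methylene lactone with 9α-OH, 6β-OSiEt3, acetal arm | C=C[C@]1(C)[C@H](O)[C@@H]2OC(=O)C(=C)[C@H]2[C@@H](O[Si](CC)(CC)CC)[C@H]1C(=C)C3OCC(C)(C)CO3 | intermediate
23 | 9α-angelate of 22 | C=C[C@]1(C)[C@H](OC(=O)/C(C)=C\C)[C@@H]2OC(=O)C(=C)[C@H]2[C@@H](O[Si](CC)(CC)CC)[C@H]1C(=C)C3OCC(C)(C)CO3 | intermediate
24 | CNP0320538.1 | C=C[C@]1(C)[C@H](OC(=O)/C(C)=C\C)[C@@H]2OC(=O)C(=C)[C@H]2[C@@H](O)[C@H]1C(=C)C=O | target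

Total step count: 18. Longest linear sequence: 18 steps (1 → 24).

**Steps most likely to fail**

Step 15. The acyl transfer may stall at the cyclic carbonate, or intermolecular condensation of the aldehyde enolate may outrun the ring-opening relay. The fallback uses known chemistry and sets out from 19. With Cs2CO3 and CO2 in DMF the cyclic carbonate 20 is made and isolated. K2CO3 in MeOH then removes the carbonate carbon, and the 8α,9α-diol aldehyde should close to the trans-fused lactol F1. α-Methylenation of this masked aldehyde with aqueous formaldehyde, pyrrolidine and propionic acid should give the α-methylene lactol F2, and oxidation with Ag2CO3 on Celite comes back to the route at 22.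

Step 14. Opening of the hindered epoxide may be slow or unselective, through attack at C9 or participation of the aldehyde oxygen at C8. The fallback sets out from 16, before the aldehyde is unmasked. Dihydroxylation of the ring alkene from the α face with OsO4 (cat.) and N-methylmorpholine N-oxide should give the 8α,9α-diol amide F3. Camphorsulfonic acid in toluene at 80 °C should lactonise the 8α-hydroxyl onto the amide to the saturated trans-fused hydroxy lactone F4. Formylation with HCO2Et and NaH comes back to the route at 21.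

Step 3. The α-branched alkenylboronate may transmetalate poorly, giving low conversion, low enantioselectivity or double addition. The fallback sets out from 2 and 5: the alane 3, generated as in step 2, is used directly in a copper-catalysed enantioselective conjugate addition (Cu(OTf)2, chiral phosphoramidite ligand, Et2O, −30 °C) and comes back to the route at 6. No new compound arises.

Further compounds
F1 | step 15 | trans-fused lactol (8α-O–CH(OH)–CH2–C7) with 9α-OH, 6β-OSiEt3, acetal arm | C=C[C@]1(C)[C@H](O)[C@@H]2OC(O)C[C@H]2[C@@H](O[Si](CC)(CC)CC)[C@H]1C(=C)C3OCC(C)(C)CO3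
F2 | step 15 | α-methylene lactol | C=C[C@]1(C)[C@H](O)[C@@H]2OC(O)C(=C)[C@H]2[C@@H](O[Si](CC)(CC)CC)[C@H]1C(=C)C3OCC(C)(C)CO3
F3 | step 14 | 8α,9α-diol amide | C=C[C@]1(C)[C@H](O)[C@H](O)[C@@H](CC(=O)N(C)C)[C@@H](O[Si](CC)(CC)CC)[C@H]1C(=C)C2OCC(C)(C)CO2
F4 | step 14 | saturated trans-fused 8α,12-lactone with 9α-OH | C=C[C@]1(C)[C@H](O)[C@@H]2OC(=O)C[C@H]2[C@@H](O[Si](CC)(CC)CC)[C@H]1C(=C)C3OCC(C)(C)CO3
F0 | step 3 | none | none
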